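## Retrosynthetic overview

1. Target 10 ⇐ ketone 9 (methylenation at C1) ⇐ enedione 8 (bromomethylenation at C9). Locants: ring A = C1–C5, spiro atom = C6, ring B = C7–C11.
2. 8 ⇐ formyl ketone 5 + methyl vinyl ketone 6 by Michael addition/aldol condensation. Ring B is closed last and the spiro centre is set by axial attack on the ring A enolate.
3. 5 (ring A, C5–C6 bond) ⇐ oxane enol ether 4 by a bromonium-relayed 1,3-O→C shift that never breaks the C–Br bond.
4. 4 ⇐ keto aldehyde 3 by catalytic enantioselective 6-endo bromoetherification: this C–O bond formation installs the only catalyst-controlled stereocentre (C–Br). 3 ⇐ sulcatone 1 + a formate.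
5. Ring order: oxane (C–O) first, transposed into carbocycle A, then carbocycle B.

Assumption: the sense of induction in step 2 is assigned by analogy; if (DHQD)2PHAL gives the (S)-bromide, the pseudo-enantiomeric (DHQ)2PHAL is used instead.

## Route

Step 1
Reactants: 1 6-methylhept-5-en-2-one (sulcatone)
Product: 3 (1Z)-1-hydroxy-7-methylocta-1,6-dien-3-one (chelated enol of 7-methyl-3-oxooct-6-enal), via kinetic lithium enolate 2 (not isolated)
Conditions: LiN(iPr)2 (1.1 equiv), THF, −78 °C; then HCO2CH2CF3 (1.3 equiv), −78 → 0 °C; aq. HCl work-up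
Reagents that add atoms: 2,2,2-trifluoroethyl formate, O=COCC(F)(F)F
Why: Crossed Claisen formylation: the amide base removes a methyl proton kinetically and the activated formate acylates the terminal enolate, the product being held as its lithium chelate until work-up; no stereocentre is formed.

Step 2
Reactants: 3 (1Z)-1-hydroxy-7-methylocta-1,6-dien-3-one
Product: 4 (2Z)-2-[(5R)-5-bromo-6,6-dimethyloxan-2-ylidene]acetaldehyde
Conditions: N-bromosuccinimide (1.05 equiv), hydroquinidine 1,4-phthalazinediyl diether [(DHQD)2PHAL] (10 mol %), CHCl3–hexane 1:1, −50 °C, dark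
Reagents that add atoms: N-bromosuccinimide, O=C1CCC(=O)N1Br
Why: Catalytic asymmetric bromocycloetherification (bromolactonisation-type): the acidic, carboxylic-acid-like enol O–H is held by the quinuclidine base while catalyst-bound Br+ is delivered to one face of the prenyl alkene, and anti, Markovnikov 6-endo attack of the enol oxygen at the tertiary carbon forms the C–O bond and fixes the (R)-C–Br centre.

Step 3
Reactants: 4 (2Z)-2-[(5R)-5-bromo-6,6-dimethyloxan-2-ylidene]acetaldehyde
Product: 5 (2Z,4R)-4-bromo-2-(hydroxymethylidene)-3,3-dimethylcyclohexan-1-one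
Conditions: HNTf2 (10 mol %), (CF3)2CHOH–CH2Cl2 1:4, −20 → 0 °C
Reagents that add atoms: none
Why: Proposed new method: acid-catalysed, bromonium-relayed 1,3-O→C shift — protonation of the vinylogous formate makes the enol oxygen a leaving group, the anti-disposed neighbouring bromine expels it from the tertiary carbon to give a bromonium ion/enol pair in the cation-stabilising fluoroalcohol, O-return only regenerates 4 whereas 6-(enolendo) attack of the enol carbon at the tertiary terminus is irreversible and forms the C–C bond of ring A, and the C–Br carbon keeps all four substituents so its configuration is retained; closest known chemistry is the Lewis-acid Ferrier-type (Petasis–Ferrier) O→C rearrangement of cyclic enol ethers and the stereospecific generation of bromonium ions from enantioenriched bromohydrin derivatives or vicinal bromochlorides for cation–π cyclisation.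

Step 4
Reactants: 5 (2Z,4R)-4-bromo-2-(hydroxymethylidene)-3,3-dimethylcyclohexan-1-one; 6 but-3-en-2-one (methyl vinyl ketone)
Product: 8 (4R,6R)-4-bromo-5,5-dimethylspiro[5.5]undec-7-ene-1,9-dione, via Michael adduct 7 (not isolated)
Conditions: 6 (1.5 equiv), Et3N (0.2 equiv), toluene, 0 → 23 °C; then TsOH·H2O (0.4 equiv), 4 Å MS, 80 °C
Reagents that add atoms: none
Why: Robinson-type spiroannulation: the planar chelated enolate of 5 adds to 6 axially, anti to the pseudo-axial C3 methyl of the half-chair that keeps C4–Br equatorial, which puts the oxobutyl arm axial and the formyl group equatorial and cis to bromine (the 6R centre of 8), and acid-catalysed aldol condensation of the methyl ketone onto the aldehyde (far more electrophilic than the hindered ring ketone) then closes ring B.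

Step 5
Reactants: 8 (4R,6R)-4-bromo-5,5-dimethylspiro[5.5]undec-7-ene-1,9-dione
Product: 9 (4R,6R,9Z)-4-bromo-9-(bromomethylidene)-5,5-dimethylspiro[5.5]undec-7-en-1-one
Conditions: Ph3P+CH2Br Br− (1.6 equiv), NaN(SiMe3)2 (1.5 equiv), THF, −78 °C; then 8, −78 → 0 °C; Z isomer isolated on AgNO3–SiO2
Reagents that add atoms: (bromomethyl)triphenylphosphonium bromide, BrC[P+](c1ccccc1)(c1ccccc1)c1ccccc1.[Br-]
Why: Wittig bromomethylenation with the non-stabilised ylide Ph3P=CHBr attacks only the unhindered enone carbonyl (the C1 ketone is screened by the adjacent quaternary spiro carbon), but the exocyclic geometry is only weakly biased, so a Z/E mixture is expected from which the Z isomer is separated by argentation chromatography and the E isomer is photo-equilibrated (hν, catalytic PhSSPh) and recycled; the stereocentres are untouched.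

Step 6
Reactants: 9 (4R,6R,9Z)-4-bromo-9-(bromomethylidene)-5,5-dimethylspiro[5.5]undec-7-en-1-one
Product: 10 (4R,6S,9Z)-4-bromo-9-(bromomethylidene)-5,5-dimethyl-1-methylidenespiro[5.5]undec-7-ene (target; locants as in 9)
Conditions: Cp2Ti(μ-Cl)(μ-CH2)AlMe2 (Tebbe reagent, 1.5 equiv), pyridine (cat.), THF–toluene, −40 → 0 °C
Reagents that add atoms: Tebbe reagent (drawn as Cp2Ti=CH2·ClAlMe2), C=[Ti](C1C=CC=C1)C1C=CC=C1.C[Al](C)Cl
Why: Tebbe methylenation: the small, non-basic titanium methylidene olefinates the hindered, enolisable C1 ketone without E2 loss of the secondary bromide and without touching the dienyl bromide or either stereocentre (the spiro descriptor changes from R to S only through CIP priorities).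

## Compound list

1 | 6-methylhept-5-en-2-one (sulcatone) | CC(C)=CCCC(C)=O | starting material
2 | lithium 6-methylhepta-1,5-dien-2-olate (kinetic enolate) | [Li+].[O-]C(=C)CCC=C(C)C | intermediate
3 | (1Z)-1-hydroxy-7-methylocta-1,6-dien-3-one | CC(C)=CCCC(=O)/C=C\O | intermediate
4 | (2Z)-2-[(5R)-5-bromo-6,6-dimethyloxan-2-ylidene]acetaldehyde | O=C/C=C1/CC[C@@H](Br)C(C)(C)O1 | intermediate
5 | (2Z,4R)-4-bromo-2-(hydroxymethylidene)-3,3-dimethylcyclohexan-1-one | O=C1CC[C@@H](Br)C(C)(C)/C1=C/O | intermediate
6 | but-3-en-2-one (methyl vinyl ketone) | CC(=O)C=C | starting material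
7 | (1S,3R)-3-bromo-2,2-dimethyl-6-oxo-1-(3-oxobutyl)cyclohexane-1-carbaldehyde | O=C1CC[C@@H](Br)C(C)(C)[C@]1(C=O)CCC(C)=O | intermediate
8 | (4R,6R)-4-bromo-5,5-dimethylspiro[5.5]undec-7-ene-1,9-dione | O=C1CC[C@@H](Br)C(C)(C)[C@@]12C=CC(=O)CC2 | intermediate
9 | (4R,6R,9Z)-4-bromo-9-(bromomethylidene)-5,5-dimethylspiro[5.5]undec-7-en-1-one | O=C1CC[C@@H](Br)C(C)(C)[C@@]12C=C/C(=C\Br)CC2 | intermediate
10 | (4R,6S,9Z)-4-bromo-9-(bromomethylidene)-5,5-dimethyl-1-methylidenespiro[5.5]undec-7-ene | C=C1CC[C@@H](Br)C(C)(C)[C@@]12C=C/C(=C\Br)CC2 | target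

## Step count and risks

Total steps: 6. Longest linear sequence: 6 (1 → 10).

**Step 3 (proposed new step).** The bromonium/enol pair may only return to 4, lose a proton to an allylic bromide, or pass Br+ to the enol carbon. The fallback uses known reactions, sets out from 4 and comes back at 5. Dry HCl in dioxane/CH2Cl2 at 0 °C cleaves the tert-alkyl enol ether (acidolysis with Markovnikov chloride capture, C–Br centre untouched) to (1Z,6R)-6-bromo-7-chloro-1-hydroxy-7-methyloct-1-en-3-one F3. Silylation with Me3SiCl/Et3N gives (1E,6R)-6-bromo-7-chloro-7-methyl-1-(trimethylsilyloxy)oct-1-en-3-one F4, in which oxygen can no longer return. A Reetz-type intramolecular α-tert-alkylation of the silyl enol ether with ZnCl2 in CH2Cl2 at −40 °C then closes ring A, the vicinal bromochloride ionising stereospecifically through the same bromonium ion, and aqueous work-up gives 5.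

**Step 2.** The ee may be low on a prenyl alkene, N-bromosuccinimide may brominate the enol carbon instead of the alkene, and some 5-exo ether may form. The fallback sets out from 3 and comes back at 4. Uncatalysed bromoetherification (N-bromosuccinimide added slowly, CH2Cl2, −20 °C) gives racemic (2Z)-2-(5-bromo-6,6-dimethyloxan-2-ylidene)acetaldehyde F1. Preparative chiral-stationary-phase SFC resolves it into 4 and (2Z)-2-[(5S)-5-bromo-6,6-dimethyloxan-2-ylidene]acetaldehyde F2, which is discarded. This replaces asymmetric catalysis by racemic cyclisation and enantiomer separation.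

**Step 5.** The Wittig reaction has no strong control over the exocyclic C=CHBr geometry, and the ylide may enolise 8. The fallback sets out from 8 and comes back at 9. Ramirez dibromomethylenation (CBr4, PPh3, toluene, 80 °C) gives (4R,6R)-4-bromo-9-(dibromomethylidene)-5,5-dimethylspiro[5.5]undec-7-en-1-one F5, which has no alkene geometry to control. Site-selective hydrodebromination (Pd(PPh3)4 5 mol %, Bu3SnH, toluene, 23 °C) then removes the more accessible bromine. That is expected to be the one on the flexible C10 methylene side rather than the one facing the rigid in-plane vinylic C8–H, which leaves the Z bromide 9.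

## Further compounds

F1 | step 2 | racemic (2Z)-2-(5-bromo-6,6-dimethyloxan-2-ylidene)acetaldehyde | O=C/C=C1/CCC(Br)C(C)(C)O1
F2 | step 2 | (2Z)-2-[(5S)-5-bromo-6,6-dimethyloxan-2-ylidene]acetaldehyde | O=C/C=C1/CC[C@H](Br)C(C)(C)O1
F3 | step 3 | (1Z,6R)-6-bromo-7-chloro-1-hydroxy-7-methyloct-1-en-3-one | O/C=C\C(=O)CC[C@@H](Br)C(C)(C)Cl
F4 | step 3 | (1E,6R)-6-bromo-7-chloro-7-methyl-1-(trimethylsilyloxy)oct-1-en-3-one | C[Si](C)(C)O/C=C/C(=O)CC[C@@H](Br)C(C)(C)Cl
F5 | step 5 | (4R,6R)-4-bromo-9-(dibromomethylidene)-5,5-dimethylspiro[5.5]undec-7-en-1-one | O=C1CC[C@@H](Br)C(C)(C)[C@@]12C=CC(=C(Br)Br)CC2
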